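## Structural features

The target is a hexacyclic coumaronochromone. A chromone (rings A and C) is joined to ring B twice, by the C3–C1' bond and by an oxygen bridge from C2 to C2', so that a furan (ring D) lies between them. Ring A carries a chelated 5-OH, a methyl group on C6 and an angular 2,2-dimethyl-2H-pyran (ring F) built on O7 and C8. Ring B is a hydroquinone-type ring (O2' and O5' are para) with a free 5'-OH and a dihydropyran (ring E) built on O4' and C3'. Ring E holds the only two stereocentres, the neighbouring carbinols C3'' (R) and C4'' (S), which are trans and stand next to the gem-dimethyl carbon C2''. The fragile sites are the C4'' benzylic alcohol (flanked by two oxygen-bearing ring carbons, so it ionises easily in acid), the electron-rich ring B, the ring F double bond, and C2, a ketene-acetal carbon open to nucleophiles. The real difficulty is threefold: the absolute and relative configuration of the trans-diol, the regiochemistry on both benzene rings (three different oxygens on ring B; 6-methyl against 8-methyl and angular against linear pyran on ring A), and a late union of two electron-rich halves. The key step uses the fact that, once the C3''–C4'' bond is cut, both carbons are at the aldehyde oxidation level: C4'' as an aryl aldehyde on C3', and C3'' as an α-aryloxy aldehyde hung from O4' through C2''.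

## Logic of the disconnections

**30 ⇒ 29.** Three O–Si bonds are cut. The 5'-phenol and the diol would interfere with the base-mediated union and with the palladium step, so they are carried as silyl ethers. The demand on the forward step is a non-acidic deprotection, because C4'' ionises in acid.

**29 ⇒ 28.** The C3–C1' bond of ring D is cut. It is the only carbon–carbon link between the two halves, and removing it leaves an aryl vinyl ether. The forward step needs a bromine on C1', the free C3–H of the chromone, and silyl ethers that survive carbonate at about 110 °C; for that reason O5' carries TIPS and not TBS.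

**28 ⇒ 17 + 27.** The C2–O2' bond is cut, because C2 is a vinylogous acyl carbon that takes part in addition–elimination. This gives two halves of similar size. O2' must be the only nucleophilic oxygen of 17, and C2 of 27 must carry a leaving group.

**27 ⇒ 26 ⇒ 24 + 25.** First the S–O bond, then the C8–C and O7–C bonds of ring F. In 24, C8 is the only free ring carbon and O7 the only oxygen next to it, so the pyran can only form in the angular sense. The forward steps must oxidise sulfur without touching the new double bond, and must not displace the methylthio group.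

**24 ⇒ 23 ⇒ 21 ⇒ 20 ⇒ 18.** Two O–CH3 bonds, then ring C (C2 comes from CS2), then the acetyl C–C bond, then a C–O bond made through C–H borylation. Closing ring C on a ring with two different free ortho-hydroxyls would give a 6-methyl/8-methyl mixture. In 21 only the future O1 is free, because the two oxygens flanking the methyl group are the identical ether oxygens of the symmetric phenol 20. The regiochemical problem of ring A is thereby reduced to symmetry. The price is a sterically controlled C–H borylation of 18 and a demethylation that spares the S-methyl group.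

**17 ⇒ 16 ⇒ 15 ⇒ 13.** The C–Br bond, the O–allyl bond and three O–Si bonds. Bromination is placed after deallylation, because the free phenol directs cleanly to its only open ortho position. Allyl is kept on O2' up to this point because it survives hydride, carbene, acid and silylation, and leaves under neutral conditions.

**13 ⇒ 12 ⇒ 11.** The C4''–H bond and the O–PMB bond. The trans-diol is derived from the ketol by intramolecular hydride delivery, so C4'' is set from C3''. The PMB group is removed while C4'' is still a ketone, since the benzylic alcohol made later would not tolerate acid.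

**11 ⇒ 10.** The C3''–C4'' bond, the strategic cut. Ring E and the stereocentre disappear and an achiral dialdehyde remains. The forward step requires the carbene to engage the aryl aldehyde and not the α-aryloxy aldehyde, and a base weak enough not to enolise the product.

**10 ⇒ 9 ⇒ 8 ⇒ 6 + 7.** Oxidation-level changes and the O4'–C2'' bond. Ester 7 carries the quaternary carbon; taking both carbonyls of 8 to the alcohol level and back avoids having to tell them apart. The forward demand is an SN2 reaction at a tertiary carbon by a hindered phenoxide. Since O5' stands next to that phenoxide, it must carry a group that cannot migrate, which is why PMB and not a silyl group is used up to 11.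

**6 ⇒ 5 ⇒ 3 ⇒ 2 ⇒ 1.** The formyl C–C bond, a C–O bond made by Baeyer–Villiger oxidation, and two protecting groups. Compound 1 already has the para oxygen pair of ring B. Its formyl carbon marks the place of O4', and the new formyl group then enters at the only free position ortho to that new hydroxyl. The forward demand is a selective mono-allylation of 1.

## Other disconnections considered

**Alternative 1:** The cut is the C3–C1' bond of ring D. In the forward step, zerovalent palladium inserts into the C1'–Br bond of the tris-TBS 2-(2-bromoaryloxy)chromone A1 and arylates the chromone C3–H to give the tris-TBS ether A2.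
- In its favour: it is convergent, touches no stereocentre, has only one C–H within reach, and follows from a simple addition–elimination.
- Against it, as the organising idea of a route: it is silent on ring E, where the stereochemical problem lies, and the silyl pattern of A1 and A2 puts an aryl TBS ether under hot carbonate.
- A plan built on it would most naturally make ring E by asymmetric epoxidation of a 2,2-dimethylchromene and opening with water. The SN1 character of a benzylic carbon flanked by two oxygens would then threaten the trans selectivity.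
- Comparison: on construction of the core it is the equal of the chosen plan, which uses this very closure as step 21 with TIPS on O5'. On step economy an epoxidation-based version would be shorter by several steps, and is the better there. On stereocontrol the chosen plan is the stronger, because C3'' is set by a catalyst at a carbon that cannot ionise, and C4'' by internal hydride delivery.

**Alternative 2:** The cut is the O1–C8a bond of ring C. In the forward step, the enolate of the 3-(2-bromoaroyl)benzofuran-2(3H)-one A3 closes the pyranone by intramolecular O-arylation under CuI (copper iodide) catalysis, giving the 5-O-allyl tris-silyl ether A4.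
- In its favour: O-arylation of 1-(2-haloaryl)-1,3-dicarbonyl compounds to chromones is an established reaction class. Only the lactone-derived oxygen can reach C8a, since the ketone oxygen would close a four-membered ring.
- Also in its favour, and better than the chosen plan: ring A needs only the two oxygens that flank the methyl group, so the 6-methyl/8-methyl question never arises. The chosen plan spends a C–H borylation and a demethylation on it.
- Against it: the bromine must sit meta to both ring-A oxygens, which needs directed metalation next to the carboxyl group. Ring B must be homologated at C1' to an arylacetic acid and lactonised. The lactone enolate can be O-acylated or opened. The 5-OH must be masked and freed again.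
- Comparison: it is the equal of the chosen plan for ring E, since A3 can take the same benzoin chemistry. It is sound mechanistically. It is longer in the ring-B series and in protecting-group steps.

**Alternative 3:** The cuts are the C4–C3 and O1–C2 bonds. In the forward step, light or heat expels acetone from the ring-A benzodioxinone A5. The resulting ortho-quinoid ketene is captured by the C2=C3 bond of the ring-B 2-silyloxybenzofuran A6 (C3 to the ketene carbon, phenolic oxygen to C2). Loss of silanol then gives the 5-O-acetyl tris-TBS ether A7.
- In its favour: it forms two bonds and ring C in one operation from two halogen-free partners, without a metal. In convergence and bonds formed per step it is better than the chosen plan.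
- Against it: capture of such ketenes by a carbon π-nucleophile in a [4+2] sense has far less precedent than capture by alcohols or amines. The 2H-chromene of ring F is prone to photochemical ring opening, which argues against light, and the thermal variant needs high temperature. A6 is a hydrolytically fragile ketene acetal that may be C-acylated without closing. A5 brings back the question of which ortho-hydroxyl is engaged on ring A, and needs an acetate that must later be removed.
- Comparison: it is the equal of the chosen plan for ring E. It is potentially the shortest route, and the least certain.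

Key step: step 8

Remark: the (3''R) diol and the (S)-ketol describe the same spatial arrangement at C3'', because C4 outranks C2 once it is a carbonyl; the structures needed no correction.
Remark: the sense of induction of the aminoindanol-derived triazolium salt is assigned by analogy only; "(5aS,10bR)" in step 8 stands for the antipode that directs attack to the Re face of the acceptor aldehyde, both antipodes being commercial.
Remark: sulfoxide 27 is racemic at sulfur, which is of no consequence because the group leaves in step 20.
Abbreviations: PMB = 4-methoxybenzyl, TBS = tert-butyldimethylsilyl, TIPS = triisopropylsilyl.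

## Steps

Step 1
Reactants: 1 2,5-dihydroxybenzaldehyde
Product: 2 5-(allyloxy)-2-hydroxybenzaldehyde
Conditions: allyl bromide (1.0 equiv), K2CO3 (1.1 equiv), acetone, reflux
Reagents that add atoms: allyl bromide, C=CCBr
Why: Williamson ether synthesis; the 2-OH is held in a hydrogen bond to the formyl group and its phenoxide is a vinylogous carboxylate, so with one equivalent of halide the non-chelated 5-oxygen should be the kinetic nucleophile.

Step 2
Reactants: 2 5-(allyloxy)-2-hydroxybenzaldehyde
Product: 3 5-(allyloxy)-2-[(4-methoxybenzyl)oxy]benzaldehyde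
Conditions: 4-methoxybenzyl chloride, K2CO3, n-Bu4NI (cat.), DMF, 60 °C
Reagents that add atoms: 4-methoxybenzyl chloride, COc1ccc(CCl)cc1
Why: Williamson ether synthesis on the remaining chelated phenol under more forcing conditions; an alkyl-type group is chosen because this oxygen will stand next to a phenoxide in steps 4 and 5, where a silyl group could migrate or be lost.

Step 3
Reactants: 3 5-(allyloxy)-2-[(4-methoxybenzyl)oxy]benzaldehyde
Product: 5 5-(allyloxy)-2-[(4-methoxybenzyl)oxy]phenol, via aryl formate 4 (not isolated)
Conditions: mCPBA, CH2Cl2, 0 °C → rt; then K2CO3 (cat.), MeOH, 0 °C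
Reagents that add atoms: 3-chloroperoxybenzoic acid, OOC(=O)c1cccc(Cl)c1
Why: Baeyer–Villiger oxidation (Dakin-type) of an electron-rich benzaldehyde, in which the dialkoxyaryl group migrates, followed by mild methanolysis of the formate; the monosubstituted allyl alkene is epoxidised far more slowly than the aldehyde is oxidised.

Step 4
Reactants: 5 5-(allyloxy)-2-[(4-methoxybenzyl)oxy]phenol
Product: 6 6-(allyloxy)-2-hydroxy-3-[(4-methoxybenzyl)oxy]benzaldehyde
Conditions: MgCl2, Et3N, (CH2O)n, MeCN, reflux
Reagents that add atoms: paraformaldehyde (as formaldehyde), C=O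
Why: Magnesium-mediated ortho-formylation (Casnati–Skattebøl): the magnesium phenoxide delivers formaldehyde to its ortho position and a second equivalent oxidises the hydroxymethyl stage by hydride transfer; the other ortho position carries the PMB ether, so only one regioisomer can form.

Step 5
Reactants: 6 6-(allyloxy)-2-hydroxy-3-[(4-methoxybenzyl)oxy]benzaldehyde; 7 ethyl 2-bromo-2-methylpropanoate
Product: 8 ethyl 2-{3-(allyloxy)-2-formyl-6-[(4-methoxybenzyl)oxy]phenoxy}-2-methylpropanoate
Conditions: 7 (3 equiv), Cs2CO3, DMF, 60 °C
Reagents that add atoms: none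
Why: Williamson ether synthesis with a tertiary α-bromo ester, the standard entry to aryloxyisobutyrates; the excess of 7 offsets its competing dehydrobromination, and the neighbouring PMB ether, unlike a silyl ether, cannot move to the phenoxide.

Step 6
Reactants: 8 ethyl 2-{3-(allyloxy)-2-formyl-6-[(4-methoxybenzyl)oxy]phenoxy}-2-methylpropanoate
Product: 9 2-{3-(allyloxy)-2-(hydroxymethyl)-6-[(4-methoxybenzyl)oxy]phenoxy}-2-methylpropan-1-ol
Conditions: LiAlH4, THF, 0 °C; aq. KNaC4H4O6 work-up
Reagents that add atoms: none
Why: Hydride reduction of ester and aldehyde together to the diol, so that the two carbonyl carbons need not be distinguished; the aryl ethers and the allyl group are inert.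

Step 7
Reactants: 9 2-{3-(allyloxy)-2-(hydroxymethyl)-6-[(4-methoxybenzyl)oxy]phenoxy}-2-methylpropan-1-ol
Product: 10 6-(allyloxy)-3-[(4-methoxybenzyl)oxy]-2-[(2-methyl-1-oxopropan-2-yl)oxy]benzaldehyde
Conditions: Dess–Martin periodinane, NaHCO3, CH2Cl2, 0 °C → rt
Reagents that add atoms: none
Why: Dess–Martin oxidation of the benzylic and the neopentyl primary alcohol; a buffered, non-sulfonium oxidant is chosen because the 2,6-dialkoxybenzylic alcohol ionises easily, and the aliphatic aldehyde has no α-hydrogen to lose.

Step 8
Reactants: 10 6-(allyloxy)-3-[(4-methoxybenzyl)oxy]-2-[(2-methyl-1-oxopropan-2-yl)oxy]benzaldehyde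
Product: 11 (S)-5-(allyloxy)-3-hydroxy-8-[(4-methoxybenzyl)oxy]-2,2-dimethylchroman-4-one
Conditions: (5aS,10bR)-2-(pentafluorophenyl)-5a,10b-dihydro-4H,6H-indeno[2,1-b][1,2,4]triazolo[4,3-d][1,4]oxazin-2-ium tetrafluoroborate (15 mol %), i-Pr2NEt (15 mol %), toluene, rt, argon
Reagents that add atoms: none
Why: The carbene released from the triazolium salt adds to the aryl aldehyde, proton transfer gives the Breslow enaminol (an acyl anion equivalent), and its nucleophilic carbon attacks the tethered aliphatic aldehyde before the adduct collapses to the ketone and frees the carbene. The closest known reaction type is the carbene-catalysed enantioselective intramolecular crossed benzoin that gives 3-hydroxychroman-4-ones from 2-(2-oxoalkoxy)benzaldehydes, established mainly with ketone acceptors. Ring E closes in the 6-exo-trig mode, assisted by the gem-dimethyl group (Thorpe–Ingold effect). C3'' is set under catalyst control: the indane wall of the catalyst shields one face of the enaminol, the acceptor carbonyl is held by a hydrogen bond to the enaminol OH, and attack on the Re face of the aldehyde gives (S). The step needs the carbene to add to the aryl aldehyde and not to the aliphatic one; this rests on the α-quaternary centre, which makes the aliphatic aldehyde a neopentyl-type carbonyl that bulky triazolylidenes approach slowly and that is a poor acyl donor. The acceptor has no α-hydrogen, so aldol and enolisation paths are closed, and the aryl ketone is the conjugated, thermodynamically preferred acyloin. A weak amine base in substoichiometric amount and a non-polar solvent are used so that the product, whose C3''–H is α to the ketone, is not epimerised.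

Step 9
Reactants: 11 (S)-5-(allyloxy)-3-hydroxy-8-[(4-methoxybenzyl)oxy]-2,2-dimethylchroman-4-one
Product: 12 (S)-5-(allyloxy)-3,8-dihydroxy-2,2-dimethylchroman-4-one
Conditions: TFA, anisole, CH2Cl2, 0 °C
Reagents that add atoms: none
Why: Acidolysis of the aryl PMB ether (SN1, the benzyl cation being trapped by anisole); it is done here because C4'' is still a ketone and no ionisable benzylic alcohol is exposed to acid, and the short contact at 0 °C should keep enolisation of the ketol negligible.

Step 10
Reactants: 12 (S)-5-(allyloxy)-3,8-dihydroxy-2,2-dimethylchroman-4-one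
Product: 13 (3R,4S)-5-(allyloxy)-2,2-dimethylchromane-3,4,8-triol
Conditions: Me4NBH(OAc)3, MeCN/AcOH, −30 °C
Reagents that add atoms: none
Why: Hydroxyl-directed reduction (Evans–Saksena type): the C3 hydroxyl exchanges an acetate on boron and the alkoxyborohydride delivers hydride to the C4 carbonyl from the face of the C3–O bond, so the new hydroxyl is forced trans and C4 becomes (S); the free reagent is too weak to reduce the hindered aryl ketone intermolecularly.

Step 11
Reactants: 13 (3R,4S)-5-(allyloxy)-2,2-dimethylchromane-3,4,8-triol
Product: 15 (3R,4S)-5-(allyloxy)-3,4-bis[(tert-butyldimethylsilyl)oxy]-2,2-dimethyl-8-[(triisopropylsilyl)oxy]chromane, via mono-TIPS ether 14 (not isolated)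
Conditions: TIPSCl, imidazole, CH2Cl2, rt; then 2,6-lutidine, TBSOTf, 0 °C → rt
Reagents that add atoms: chlorotriisopropylsilane, CC(C)[Si](Cl)(C(C)C)C(C)C; tert-butyldimethylsilyl trifluoromethanesulfonate, CC(C)(C)[Si](C)(C)OS(=O)(=O)C(F)(F)F
Why: Silyl ether formation in two stages: the silyl chloride with imidazole takes only the phenol, the two secondary hydroxyls being neopentyl-like and flanked, and the silyl triflate then caps both; TIPS is put on the phenol because it must survive carbonate in steps 20 and 21, TBS on the diol because a silyloxy group is a poor leaving group beside the phenoxide made later.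

Step 12
Reactants: 15 (3R,4S)-5-(allyloxy)-3,4-bis[(tert-butyldimethylsilyl)oxy]-2,2-dimethyl-8-[(triisopropylsilyl)oxy]chromane
Product: 16 (3R,4S)-3,4-bis[(tert-butyldimethylsilyl)oxy]-2,2-dimethyl-8-[(triisopropylsilyl)oxy]chroman-5-ol
Conditions: Pd(PPh3)4 (5 mol %), morpholine, THF, rt
Reagents that add atoms: none
Why: Tsuji–Trost deallylation: zerovalent palladium ionises the allyl aryl ether and morpholine traps the allyl fragment; silyl ethers are untouched under these neutral conditions.

Step 13
Reactants: 16 (3R,4S)-3,4-bis[(tert-butyldimethylsilyl)oxy]-2,2-dimethyl-8-[(triisopropylsilyl)oxy]chroman-5-ol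
Product: 17 (3R,4S)-6-bromo-3,4-bis[(tert-butyldimethylsilyl)oxy]-2,2-dimethyl-8-[(triisopropylsilyl)oxy]chroman-5-ol
Conditions: NBS (1.0 equiv), i-Pr2NH (cat.), CH2Cl2, −78 → 0 °C
Reagents that add atoms: N-bromosuccinimide, O=C1CCC(=O)N1Br
Why: Electrophilic aromatic bromination ortho to the free phenol; the para position carries the silyloxy group and the other ortho position is the ring-fusion carbon, so only C6 (C1' of ring B) is open, and one equivalent at low temperature should avoid oxidation to a quinone.

Step 14
Reactants: 18 1,3-dimethoxy-2-methylbenzene (2,6-dimethoxytoluene)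
Product: 20 3,5-dimethoxy-4-methylphenol, via arylboronic ester 19 (not isolated)
Conditions: [Ir(OMe)(cod)]2 (1.5 mol %), 4,4'-di-tert-butyl-2,2'-bipyridine, B2pin2 (0.55 equiv), THF, 80 °C; then KHSO5 (as 2KHSO5·KHSO4·K2SO4), acetone/H2O, rt
Reagents that add atoms: potassium peroxymonosulfate (the new oxygen), [K+].[O-]S(=O)(=O)OO; bis(pinacolato)diboron (boron of 19 only), CC1(C)OB(OC1(C)C)B1OC(C)(C)C(C)(C)O1
Why: Iridium-catalysed C–H borylation (Hartwig–Miyaura) is sterically controlled and takes the one C–H that has no ortho substituent, para to the methyl group; oxidation of the C–B bond in the same flask gives the phenol, in which the future O1 is the only free hydroxyl.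

Step 15
Reactants: 20 3,5-dimethoxy-4-methylphenol
Product: 21 1-(6-hydroxy-2,4-dimethoxy-3-methylphenyl)ethan-1-one
Conditions: Ac2O, BF3·OEt2, AcOH, 80 °C; aqueous work-up
Reagents that add atoms: acetic anhydride, CC(=O)OC(C)=O
Why: Friedel–Crafts acylation (through O-acetylation and Fries rearrangement) ortho to the phenol; the two ortho positions are equivalent by symmetry and the para position is blocked by methyl, so a single ketone can form.

Step 16
Reactants: 21 1-(6-hydroxy-2,4-dimethoxy-3-methylphenyl)ethan-1-one
Product: 23 5,7-dimethoxy-6-methyl-2-(methylsulfanyl)-4H-chromen-4-one, via thione salt 22 (not isolated)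
Conditions: KOtBu (3.3 equiv), CS2, THF, 0 °C → rt; then MeI (3.3 equiv), rt
Reagents that add atoms: carbon disulfide, S=C=S; iodomethane, CI
Why: Claisen-type condensation of the ketone enolate with CS2, attack of the only free phenoxide on the dithioate with loss of hydrosulfide to close ring C, then S-methylation of the ambident thione anion at its soft sulfur; closure can use only the one free oxygen, which fixes the 6-methyl pattern.

Step 17
Reactants: 23 5,7-dimethoxy-6-methyl-2-(methylsulfanyl)-4H-chromen-4-one
Product: 24 5,7-dihydroxy-6-methyl-2-(methylsulfanyl)-4H-chromen-4-one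
Conditions: BBr3 (4 equiv), CH2Cl2, −78 °C → rt
Reagents that add atoms: none
Why: Lewis-acid cleavage of both aryl methyl ethers, the 5-OMe through the chelate with the C4 carbonyl and the 7-OMe twisted out of conjugation by the flanking methyl; methyl sulfides are normally inert to BBr3, and no acid-sensitive group is present yet.

Step 18
Reactants: 24 5,7-dihydroxy-6-methyl-2-(methylsulfanyl)-4H-chromen-4-one; 25 3-methylbut-2-enal
Product: 26 5-hydroxy-6,8,8-trimethyl-2-(methylsulfanyl)-4H,8H-pyrano[2,3-f]chromen-4-one
Conditions: 25 (2 equiv), pyridine, 120 °C (sealed tube)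
Reagents that add atoms: none
Why: Chromenylation: aldol-type condensation at C8, dehydration to the ortho-quinone methide and 6π oxa-electrocyclisation; C8 is the only free ring carbon and only the 7-OH is next to it, so the angular pyran is the sole possible product, and pyridine cannot displace the methylthio group.

Step 19
Reactants: 26 5-hydroxy-6,8,8-trimethyl-2-(methylsulfanyl)-4H,8H-pyrano[2,3-f]chromen-4-one
Product: 27 5-hydroxy-6,8,8-trimethyl-2-(methylsulfinyl)-4H,8H-pyrano[2,3-f]chromen-4-one
Conditions: H2O2 (30 % aq., 1.1 equiv), (CF3)2CHOH, rt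
Reagents that add atoms: hydrogen peroxide, OO
Why: Chemoselective oxidation of sulfide to sulfoxide; hydrogen peroxide activated by the hydrogen-bonding solvent oxidises sulfur, should not epoxidise the ring F double bond, and stops at the sulfoxide.

Step 20
Reactants: 17 (3R,4S)-6-bromo-3,4-bis[(tert-butyldimethylsilyl)oxy]-2,2-dimethyl-8-[(triisopropylsilyl)oxy]chroman-5-ol; 27 5-hydroxy-6,8,8-trimethyl-2-(methylsulfinyl)-4H,8H-pyrano[2,3-f]chromen-4-one
Product: 28 2-{[(3R,4S)-6-bromo-3,4-bis[(tert-butyldimethylsilyl)oxy]-2,2-dimethyl-8-[(triisopropylsilyl)oxy]chroman-5-yl]oxy}-5-hydroxy-6,8,8-trimethyl-4H,8H-pyrano[2,3-f]chromen-4-one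
Conditions: K2CO3 (1.2 equiv), DMF, rt → 40 °C
Reagents that add atoms: none
Why: Addition–elimination (vinylogous acyl substitution) at C2 of the chromone: the ortho-bromophenoxide of 17, the most acidic phenol present, adds and methanesulfenate leaves; the chelated 5-OH of 27 stays protonated and keeps C2 electrophilic.

Step 21
Reactants: 28 2-{[(3R,4S)-6-bromo-3,4-bis[(tert-butyldimethylsilyl)oxy]-2,2-dimethyl-8-[(triisopropylsilyl)oxy]chroman-5-yl]oxy}-5-hydroxy-6,8,8-trimethyl-4H,8H-pyrano[2,3-f]chromen-4-one
Product: 29 O5'-triisopropylsilyl O3'',O4''-bis(tert-butyldimethylsilyl) ether of the target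
Conditions: Pd(OAc)2 (10 mol %), PCy3·HBF4 (20 mol %), K2CO3 (2 equiv), pivalic acid (30 mol %), N,N-dimethylacetamide, 110 °C
Reagents that add atoms: none
Why: Palladium-catalysed intramolecular direct arylation: oxidative addition into the C1'–Br bond, carboxylate-assisted palladation of the electron-rich C3–H and reductive elimination close the furan; the closest precedent is the closure of 4-(2-bromoaryloxy)coumarins to coumestans, and C3 is the only C–H within reach.

Step 22
Reactants: 29 O5'-triisopropylsilyl O3'',O4''-bis(tert-butyldimethylsilyl) ether of the target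
Product: 30 CNP0351839.1, the (3''R,4''S)-trans-diol coumaronochromone
Conditions: n-Bu4NF, AcOH (1:1), THF, rt → 45 °C
Reagents that add atoms: none
Why: Fluoride-mediated desilylation of the aryl TIPS and both secondary TBS ethers; acetic acid buffers the medium, and acidic reagents that could ionise C4'' are avoided, so neither stereocentre is touched.

## Compound list

1 | 2,5-dihydroxybenzaldehyde | O=Cc1cc(O)ccc1O | starting material
2 | 5-(allyloxy)-2-hydroxybenzaldehyde | O=Cc1cc(OCC=C)ccc1O | intermediate
3 | 5-(allyloxy)-2-[(4-methoxybenzyl)oxy]benzaldehyde | O=Cc1cc(OCC=C)ccc1OCc1ccc(OC)cc1 | intermediate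
4 | 5-(allyloxy)-2-[(4-methoxybenzyl)oxy]phenyl formate | O=COc1cc(OCC=C)ccc1OCc1ccc(OC)cc1 | intermediate
5 | 5-(allyloxy)-2-[(4-methoxybenzyl)oxy]phenol | Oc1cc(OCC=C)ccc1OCc1ccc(OC)cc1 | intermediate
6 | 6-(allyloxy)-2-hydroxy-3-[(4-methoxybenzyl)oxy]benzaldehyde | O=Cc1c(O)c(OCc2ccc(OC)cc2)ccc1OCC=C | intermediate
7 | ethyl 2-bromo-2-methylpropanoate | CCOC(=O)C(C)(C)Br | starting material
8 | ethyl 2-{3-(allyloxy)-2-formyl-6-[(4-methoxybenzyl)oxy]phenoxy}-2-methylpropanoate | CCOC(=O)C(C)(C)Oc1c(C=O)c(OCC=C)ccc1OCc1ccc(OC)cc1 | intermediate
9 | 2-{3-(allyloxy)-2-(hydroxymethyl)-6-[(4-methoxybenzyl)oxy]phenoxy}-2-methylpropan-1-ol | OCC(C)(C)Oc1c(CO)c(OCC=C)ccc1OCc1ccc(OC)cc1 | intermediate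
10 | 6-(allyloxy)-3-[(4-methoxybenzyl)oxy]-2-[(2-methyl-1-oxopropan-2-yl)oxy]benzaldehyde | O=Cc1c(OCC=C)ccc(OCc2ccc(OC)cc2)c1OC(C)(C)C=O | intermediate
11 | (S)-5-(allyloxy)-3-hydroxy-8-[(4-methoxybenzyl)oxy]-2,2-dimethylchroman-4-one | C=CCOc1c2c(c(OCc3ccc(OC)cc3)cc1)OC(C)(C)[C@H](O)C2=O | intermediate
12 | (S)-5-(allyloxy)-3,8-dihydroxy-2,2-dimethylchroman-4-one | C=CCOc1c2c(c(O)cc1)OC(C)(C)[C@H](O)C2=O | intermediate
13 | (3R,4S)-5-(allyloxy)-2,2-dimethylchromane-3,4,8-triol | C=CCOc1c2c(c(O)cc1)OC(C)(C)[C@H](O)[C@H]2O | intermediate
14 | (3R,4S)-5-(allyloxy)-2,2-dimethyl-8-[(triisopropylsilyl)oxy]chromane-3,4-diol | C=CCOc1c2c(c(O[Si](C(C)C)(C(C)C)C(C)C)cc1)OC(C)(C)[C@H](O)[C@H]2O | intermediate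
15 | (3R,4S)-5-(allyloxy)-3,4-bis[(tert-butyldimethylsilyl)oxy]-2,2-dimethyl-8-[(triisopropylsilyl)oxy]chromane | C=CCOc1c2c(c(O[Si](C(C)C)(C(C)C)C(C)C)cc1)OC(C)(C)[C@H](O[Si](C)(C)C(C)(C)C)[C@H]2O[Si](C)(C)C(C)(C)C | intermediate
16 | (3R,4S)-3,4-bis[(tert-butyldimethylsilyl)oxy]-2,2-dimethyl-8-[(triisopropylsilyl)oxy]chroman-5-ol | Oc1c2c(c(O[Si](C(C)C)(C(C)C)C(C)C)cc1)OC(C)(C)[C@H](O[Si](C)(C)C(C)(C)C)[C@H]2O[Si](C)(C)C(C)(C)C | intermediate
17 | (3R,4S)-6-bromo-3,4-bis[(tert-butyldimethylsilyl)oxy]-2,2-dimethyl-8-[(triisopropylsilyl)oxy]chroman-5-ol | Oc1c2c(c(O[Si](C(C)C)(C(C)C)C(C)C)cc1Br)OC(C)(C)[C@H](O[Si](C)(C)C(C)(C)C)[C@H]2O[Si](C)(C)C(C)(C)C | intermediate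
18 | 1,3-dimethoxy-2-methylbenzene (2,6-dimethoxytoluene) | COc1cccc(OC)c1C | starting material
19 | 2-(3,5-dimethoxy-4-methylphenyl)-4,4,5,5-tetramethyl-1,3,2-dioxaborolane | COc1cc(B2OC(C)(C)C(C)(C)O2)cc(OC)c1C | intermediate
20 | 3,5-dimethoxy-4-methylphenol | COc1cc(O)cc(OC)c1C | intermediate
21 | 1-(6-hydroxy-2,4-dimethoxy-3-methylphenyl)ethan-1-one | CC(=O)c1c(O)cc(OC)c(C)c1OC | intermediate
22 | 4-hydroxy-5,7-dimethoxy-6-methyl-2H-chromene-2-thione (present as its potassium salt) | COc1cc2oc(=S)cc(O)c2c(OC)c1C | intermediate
23 | 5,7-dimethoxy-6-methyl-2-(methylsulfanyl)-4H-chromen-4-one | CSc1cc(=O)c2c(OC)c(C)c(OC)cc2o1 | intermediate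
24 | 5,7-dihydroxy-6-methyl-2-(methylsulfanyl)-4H-chromen-4-one | CSc1cc(=O)c2c(O)c(C)c(O)cc2o1 | intermediate
25 | 3-methylbut-2-enal | CC(C)=CC=O | starting material
26 | 5-hydroxy-6,8,8-trimethyl-2-(methylsulfanyl)-4H,8H-pyrano[2,3-f]chromen-4-one | CSc1cc(=O)c2c(O)c(C)c3OC(C)(C)C=Cc3c2o1 | intermediate
27 | 5-hydroxy-6,8,8-trimethyl-2-(methylsulfinyl)-4H,8H-pyrano[2,3-f]chromen-4-one (racemic at sulfur) | CS(=O)c1cc(=O)c2c(O)c(C)c3OC(C)(C)C=Cc3c2o1 | intermediate
28 | 2-{[(3R,4S)-6-bromo-3,4-bis[(tert-butyldimethylsilyl)oxy]-2,2-dimethyl-8-[(triisopropylsilyl)oxy]chroman-5-yl]oxy}-5-hydroxy-6,8,8-trimethyl-4H,8H-pyrano[2,3-f]chromen-4-one | Cc1c2c(c3oc(Oc5c6c(c(O[Si](C(C)C)(C(C)C)C(C)C)cc5Br)OC(C)(C)[C@H](O[Si](C)(C)C(C)(C)C)[C@H]6O[Si](C)(C)C(C)(C)C)cc(=O)c3c1O)C=CC(C)(C)O2 | intermediate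
29 | O5'-triisopropylsilyl O3'',O4''-bis(tert-butyldimethylsilyl) ether of the target | Cc1c2c(c3oc4oc5c6c(c(O[Si](C(C)C)(C(C)C)C(C)C)cc5c4c(=O)c3c1O)OC(C)(C)[C@H](O[Si](C)(C)C(C)(C)C)[C@H]6O[Si](C)(C)C(C)(C)C)C=CC(C)(C)O2 | intermediate
30 | CNP0351839.1, (3''R,4''S)-trans-diol coumaronochromone (5-OH, 6-methyl, ring F on O7/C8, ring E on O4'/C3', 5'-OH) | Cc1c2c(c3oc4oc5c6c(c(O)cc5c4c(=O)c3c1O)OC(C)(C)[C@H](O)[C@H]6O)C=CC(C)(C)O2 | target

## Step count and least certain steps

Total: 22 steps. Longest linear sequence: 16 steps (steps 1–13, then 20–22). The ring-A/F branch has 6 steps (14–19).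

**Step 8 (key step).** The most likely failure is slow formation of the enaminol at an aryl aldehyde that has oxygen substituents in both ortho positions. That would give the carbene time to add to the α-aryloxy aldehyde, from which expulsion of the aryloxide (an internal redox) would destroy the substrate. A second danger is erosion of the C3'' configuration by base-induced enolisation of the product.
Fallback, setting out from 6 and returning at 11: 6 is treated with 2-methylprop-1-enylmagnesium bromide (THF, 0 °C) to give 1-{6-(allyloxy)-2-hydroxy-3-[(4-methoxybenzyl)oxy]phenyl}-3-methylbut-2-en-1-ol F1. On gentle warming with a trace of pyridinium tosylate this should lose water to an ortho-quinone methide and close by 6π oxa-electrocyclisation to 5-(allyloxy)-8-[(4-methoxybenzyl)oxy]-2,2-dimethyl-2H-chromene F2. Jacobsen epoxidation follows, with (R,R)-N,N'-bis(3,5-di-tert-butylsalicylidene)-1,2-cyclohexanediaminomanganese chloride and NaOCl; it takes conjugated cis-alkenes and should leave the terminal allyl ether alone. By analogy with other 2,2-dimethylchromenes it is expected to give (3R,4R)-5-(allyloxy)-3,4-epoxy-8-[(4-methoxybenzyl)oxy]-2,2-dimethylchromane F3. Opening with water under dilute acid gives (3R,4S)-5-(allyloxy)-8-[(4-methoxybenzyl)oxy]-2,2-dimethylchromane-3,4-diol F4; the C3–O bond is not broken, and the C4 epimer would serve equally. MnO2 then oxidises only the benzylic carbinol and gives 11.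

**Step 5.** Dehydrobromination of the tertiary bromide may outrun substitution at a phenoxide that is flanked on both sides, leaving the phenol unalkylated.
Fallback, setting out from 6 and returning at 11: the intermolecular SN2 reaction at a tertiary carbon is given up, and the tertiary C–O bond is formed by electrocyclisation instead. The detour 6 → F1 → F2 → F3 → F4 → 11 written out under step 8 needs none of 8, 9 or 10, and no further compound.

**Step 10.** The benzylic alcohol that forms may ionise in the acetic acid medium, or hydride may be delivered without the directing effect, so that the trans selectivity is lost.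
Fallback, setting out from 12 and returning at 13: reagent-controlled Noyori transfer hydrogenation, with RuCl[(R,R)-TsDPEN](p-cymene) in HCO2H/Et3N. Here the catalyst, not the neighbouring hydroxyl, selects the carbonyl face. The (R,R) complex is the one expected for the required face once the CIP priorities at C4'' are allowed for. No new compound is made.

**Step 17.** The Lewis acid activates C2 as well as the ethers. Bromide may then attack the S-methyl group or C2, with loss of the leaving-group precursor, or cleavage of the 7-methyl ether may stall.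
Fallback, setting out from 21 and returning at 24: the CS2 condensation of step 16 is worked up with acid so that 22 is isolated. BBr3 is applied at this stage, where no S-methyl group exists, to give 4,5,7-trihydroxy-6-methyl-2H-chromene-2-thione F5. Its strongly acidic thio-acid function is then methylated on sulfur alone (MeI, NaHCO3, acetone) to give 24.

**Step 21.** Hydrodebromination of the electron-rich aryl bromide, loss of the aryl silyl ether under hot carbonate, or binding of palladium by the chelating 5-hydroxy-4-keto unit may stop the closure.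
Fallback, setting out from 16 and 27 and returning at 29: bromination is omitted. Compounds 16 and 27 are joined as in step 20 to give 2-{[(3R,4S)-3,4-bis[(tert-butyldimethylsilyl)oxy]-2,2-dimethyl-8-[(triisopropylsilyl)oxy]chroman-5-yl]oxy}-5-hydroxy-6,8,8-trimethyl-4H,8H-pyrano[2,3-f]chromen-4-one F6. Ring D is then closed by an oxidative double C–H coupling with divalent palladium (Pd(OAc)2, AgOAc, pivalic acid, 110 °C), the reaction type that turns 4-aryloxycoumarins into coumestans. C1' is the only C–H ortho to the ether oxygen.

## Further compounds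

F1 | step 8 | 1-{6-(allyloxy)-2-hydroxy-3-[(4-methoxybenzyl)oxy]phenyl}-3-methylbut-2-en-1-ol (racemic) | CC(C)=CC(O)c1c(O)c(OCc2ccc(OC)cc2)ccc1OCC=C
F2 | step 8 | 5-(allyloxy)-8-[(4-methoxybenzyl)oxy]-2,2-dimethyl-2H-chromene | C=CCOc1ccc(OCc2ccc(OC)cc2)c2OC(C)(C)C=Cc12
F3 | step 8 | (3R,4R)-5-(allyloxy)-3,4-epoxy-8-[(4-methoxybenzyl)oxy]-2,2-dimethylchromane | C=CCOc1ccc(OCc2ccc(OC)cc2)c2OC(C)(C)[C@@H]3O[C@@H]3c12
F4 | step 8 | (3R,4S)-5-(allyloxy)-8-[(4-methoxybenzyl)oxy]-2,2-dimethylchromane-3,4-diol | C=CCOc1c2c(c(OCc3ccc(OC)cc3)cc1)OC(C)(C)[C@H](O)[C@H]2O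
F0 | step 5 | none | none
F0 | step 10 | none | none
F5 | step 17 | 4,5,7-trihydroxy-6-methyl-2H-chromene-2-thione | Oc1cc2oc(=S)cc(O)c2c(O)c1C
F6 | step 21 | 2-{[(3R,4S)-3,4-bis[(tert-butyldimethylsilyl)oxy]-2,2-dimethyl-8-[(triisopropylsilyl)oxy]chroman-5-yl]oxy}-5-hydroxy-6,8,8-trimethyl-4H,8H-pyrano[2,3-f]chromen-4-one | Cc1c2c(c3oc(Oc5c6c(c(O[Si](C(C)C)(C(C)C)C(C)C)cc5)OC(C)(C)[C@H](O[Si](C)(C)C(C)(C)C)[C@H]6O[Si](C)(C)C(C)(C)C)cc(=O)c3c1O)C=CC(C)(C)O2
A1 | alternative 1 | tris-TBS 2-(2-bromoaryloxy)chromone (ring-A/F chromone O-linked at C2 to the ring-B/E bromophenol) | Cc1c2c(c3oc(Oc5c6c(c(O[Si](C)(C)C(C)(C)C)cc5Br)OC(C)(C)[C@H](O[Si](C)(C)C(C)(C)C)[C@H]6O[Si](C)(C)C(C)(C)C)cc(=O)c3c1O)C=CC(C)(C)O2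
A2 | alternative 1 | tris-TBS ether of the target | Cc1c2c(c3oc4oc5c6c(c(O[Si](C)(C)C(C)(C)C)cc5c4c(=O)c3c1O)OC(C)(C)[C@H](O[Si](C)(C)C(C)(C)C)[C@H]6O[Si](C)(C)C(C)(C)C)C=CC(C)(C)O2
A3 | alternative 2 | 3-(2-bromoaroyl)benzofuran-2(3H)-one (ring-B/E lactone C-acylated by the ring-A/F 2-bromobenzoyl unit; C3 of the lactone configurationally labile) | O=C1Oc5c6c(c(O[Si](C(C)C)(C(C)C)C(C)C)cc5C1C(=O)c1c(Br)c2C=CC(C)(C)Oc2c(C)c1OCC=C)OC(C)(C)[C@H](O[Si](C)(C)C(C)(C)C)[C@H]6O[Si](C)(C)C(C)(C)C
A4 | alternative 2 | 5-O-allyl O5'-TIPS O3'',O4''-bis-TBS ether of the target | Cc1c2c(c3oc4oc5c6c(c(O[Si](C(C)C)(C(C)C)C(C)C)cc5c4c(=O)c3c1OCC=C)OC(C)(C)[C@H](O[Si](C)(C)C(C)(C)C)[C@H]6O[Si](C)(C)C(C)(C)C)C=CC(C)(C)O2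
A5 | alternative 3 | ring-A/F benzodioxinone (acetonide of the salicylic acid, 5-O-acetyl) | CC(=O)Oc1c(C)c2OC(C)(C)C=Cc2c2OC(C)(C)OC(=O)c12
A6 | alternative 3 | ring-B/E 2-(tert-butyldimethylsilyloxy)benzofuran, tris-TBS | CC(C)(C)[Si](C)(C)Oc1oc5c6c(c(O[Si](C)(C)C(C)(C)C)cc5c1)OC(C)(C)[C@H](O[Si](C)(C)C(C)(C)C)[C@H]6O[Si](C)(C)C(C)(C)C
A7 | alternative 3 | 5-O-acetyl tris-TBS ether of the target | Cc1c2c(c3oc4oc5c6c(c(O[Si](C)(C)C(C)(C)C)cc5c4c(=O)c3c1OC(C)=O)OC(C)(C)[C@H](O[Si](C)(C)C(C)(C)C)[C@H]6O[Si](C)(C)C(C)(C)C)C=CC(C)(C)O2
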